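## Retrosynthetic overview

1. The target (28) comes from the fully protected dimer 27 by one global acidolysis. 27 is cut at the C3–C4 bond of the dienoyl unit that links the halves: a Pd/Cu Stille coupling of alkenylstannane 20 (open-chain half) with iodoalkene β-lactone 26.
2. 20 comes from acylation of the (12S,13S) alcohol 19 with stannyl acid 13; 19 comes from a Stille coupling of iodoalkene 18 with stannyl ester 14 (same C3–C4 disconnection).
3. Both anti diads, (2S,3S) in 18 and (2R,3R) in 26, come from one aldehyde 10, tert-butyl acrylate and B2pin2 by a rhodium-catalysed borylative aldol coupling run with the two antipodal catalysts.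
4. 10 comes from (S)-3-bromo-2-methylpropan-1-ol by Cu-catalysed sp3–sp3 coupling with a pentenyl Grignard reagent, acetylide alkylation, Zr-catalysed carboalumination/iodination and alkene cleavage.
5. Ring order: the molecule has one ring, the β-lactone; it is closed by carboxyl-activation lactonisation (step 16) before the fragment union.

Assumption 1: the target is taken exactly as the SMILES defines it: both methyl-bearing centres R, the lactone diad (2R,3R) (trans), and the open-chain diad (12S,13S), the mirror-image anti arrangement.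
Assumption 2: one enantiomer of the Phebox rhodium complex leads to the (2S,3S) diad and the other to the (2R,3R) diad; both antipodes are used, and a test reaction assigns them to steps 9 and 13.

## Route

Step 1
Reactants: 1 (S)-3-bromo-2-methylpropan-1-ol; 2 5-bromopent-1-ene
Product: 4 (R)-2-methyloct-7-en-1-ol, via pent-4-en-1-ylmagnesium bromide 3 (not isolated)
Conditions: 2 (2.6 equiv), Mg, THF, 40 °C; then 1, Li2CuCl4 (3 mol %), THF/NMP, −20 → 0 °C; aq NH4Cl
Reagents that add atoms: magnesium, [Mg] (stays only in 3)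
Why: Kochi-type copper-catalysed sp3–sp3 cross-coupling of a primary alkyl bromide with a primary Grignard reagent (the first equivalent of 3 only turns the hydroxyl into an inert magnesium alkoxide); the stereocentre is not at a reacting carbon and is carried over unchanged (S becomes R only because the CIP ranks change).

Step 2
Reactants: 4 (R)-2-methyloct-7-en-1-ol
Product: 5 (R)-8-iodo-7-methyloct-1-ene
Conditions: I2, PPh3, imidazole, CH2Cl2, 0 °C → rt
Reagents that add atoms: iodine, [I][I]
Why: Appel-type (Garegg–Samuelsson) iodination of a primary alcohol by SN2 displacement of the oxyphosphonium group; the neighbouring stereocentre is not involved.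

Step 3
Reactants: 5 (R)-8-iodo-7-methyloct-1-ene; 6 lithium acetylide–ethane-1,2-diamine complex
Product: 7 (R)-4-methyldec-9-en-1-yne
Conditions: 6 (1.5 equiv), DMSO, 15 °C → rt
Reagents that add atoms: none
Why: SN2 alkylation of lithium acetylide in DMSO, which works on β-branched primary iodides and installs the propargyl unit without touching the stereocentre.

Step 4
Reactants: 7 (R)-4-methyldec-9-en-1-yne
Product: 9 (1E,4R)-1-iodo-2,4-dimethyldeca-1,9-diene, via alkenyldimethylalane 8 (not isolated)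
Conditions: AlMe3 (2 equiv), Cp2ZrCl2 (0.25 equiv), CH2Cl2, 0 °C → rt; then I2, THF, −30 → 0 °C
Reagents that add atoms: trimethylaluminium, C[Al](C)C (methyl group in 9, AlMe2 in 8); iodine, [I][I]
Why: Negishi zirconium-catalysed methylalumination of the terminal alkyne (syn addition, methyl to the internal carbon; the isolated terminal alkene reacts far more slowly) followed by iodinolysis of the C–Al bond with retention gives the (E)-iodoalkene.

Step 5
Reactants: 9 (1E,4R)-1-iodo-2,4-dimethyldeca-1,9-diene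
Product: 10 (6R,8E)-9-iodo-6,8-dimethylnon-8-enal
Conditions: OsO4 (2 mol %), NaIO4 (4 equiv), 2,6-lutidine, dioxane/H2O (3:1), rt
Reagents that add atoms: sodium periodate, [Na+].[O-]I(=O)(=O)=O (supplies the aldehyde oxygen through the OsO4 cycle)
Why: Lemieux–Johnson oxidative cleavage; OsO4 dihydroxylates the electron-richer monosubstituted alkene much faster than the electron-poor, hindered trisubstituted iodoalkene, and periodate cleaves the diol to the aldehyde.

Step 6
Reactants: 11 ethyl but-2-ynoate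
Product: 12 ethyl (E)-3-(tributylstannyl)but-2-enoate
Conditions: Bu3SnH, LiN(iPr)2, THF, −78 °C; CuBr·SMe2, −78 °C; then 11, MeOH (1.7 equiv), −78 °C
Reagents that add atoms: tributyltin hydride, CCCC[SnH](CCCC)CCCC
Why: Piers syn-stannylcupration of an ynoate with in situ protonation of the alkenylcopper at −78 °C (kinetic control) places tin at C3 trans to the ester, giving the (E)-β-stannyl enoate.

Step 7
Reactants: 12 ethyl (E)-3-(tributylstannyl)but-2-enoate
Product: 13 (E)-3-(tributylstannyl)but-2-enoic acid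
Conditions: LiOH, THF/MeOH/H2O, rt; dilute HCl to pH 4, 0 °C
Reagents that add atoms: lithium hydroxide, [Li+].[OH-]
Why: plain ester saponification; the β-stannyl enoate is stable to hydroxide and to brief mild acidification, and the alkene geometry is untouched.

Step 8
Reactants: 13 (E)-3-(tributylstannyl)but-2-enoic acid
Product: 14 tert-butyl (E)-3-(tributylstannyl)but-2-enoate
Conditions: Boc2O, DMAP (cat.), t-BuOH, rt
Reagents that add atoms: di-tert-butyl dicarbonate, CC(C)(C)OC(=O)OC(=O)OC(C)(C)C
Why: DMAP-catalysed tert-butyl esterification through the mixed carbonic anhydride, a non-acidic method that avoids protodestannylation.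

Step 9
Reactants: 10 (6R,8E)-9-iodo-6,8-dimethylnon-8-enal; 15 tert-butyl acrylate
Product: 17 tert-butyl (2S,3S,8R,10E)-3-hydroxy-2-(hydroxymethyl)-11-iodo-8,10-dimethylundec-10-enoate, via bis(boryl) aldol adduct 16 (not isolated)
Conditions: 15 (1.5 equiv), B2pin2 (1.2 equiv), Rh[iPr-Phebox](OAc)2(H2O) (2 mol %, antipode chosen for the (2S,3S) diad), toluene, 40 °C; then NaBO3·4H2O, THF/H2O, rt
Reagents that add atoms: bis(pinacolato)diboron, CC1(C)OB(OC1(C)C)B1OC(C)(C)C(C)(C)O1 (boron stays only in 16); sodium perborate, [Na+].[O-]OB=O (hydroxyl oxygen of the CH2OH group)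
Why: Proposed new method: an anti-selective, enantioselective rhodium-catalysed borylative aldol three-component coupling that forms the C2–C3 bond and both stereocentres at once; acetate-assisted transmetalation of B2pin2 gives a trivalent Rh–Bpin species, 1,4-borylrhodation of the acrylate (expected to be faster than insertion of the aldehyde C=O) gives the (E)-configured O-bound rhodium enolate carrying CH2Bpin (a β-boryl group cannot be eliminated, unlike a β-alkoxy group), a chair Zimmerman–Traxler addition to 10 inside the C2-symmetric Phebox pocket gives the anti aldolate with catalyst-controlled facial selectivity (the C8 centre is too remote to interfere), and Rh–O/B–B σ-bond metathesis releases 16 and regenerates Rh–Bpin, after which perborate oxidises the C–B bond; the closest known reactions are the Rh(Phebox)-catalysed anti-selective reductive aldol coupling of tert-butyl acrylate with aldehydes and hydrosilanes and the Rh(Phebox)- and copper-catalysed conjugate borylations of acrylates with B2pin2.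

Step 10
Reactants: 17 tert-butyl (2S,3S,8R,10E)-3-hydroxy-2-(hydroxymethyl)-11-iodo-8,10-dimethylundec-10-enoate
Product: 18 tert-butyl (2S,3S,8R,10E)-2-{[(tert-butyldimethylsilyl)oxy]methyl}-3-hydroxy-11-iodo-8,10-dimethylundec-10-enoate
Conditions: TBSCl (1.05 equiv), imidazole, CH2Cl2, −10 °C
Reagents that add atoms: tert-butyldimethylsilyl chloride, CC(C)(C)[Si](C)(C)Cl
Why: selective silylation of the primary hydroxyl of a 1,3-diol under steric control leaves the secondary carbinol free for the later acylation.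

Step 11
Reactants: 18 tert-butyl (2S,3S,8R,10E)-2-{[(tert-butyldimethylsilyl)oxy]methyl}-3-hydroxy-11-iodo-8,10-dimethylundec-10-enoate; 14 tert-butyl (E)-3-(tributylstannyl)but-2-enoate
Product: 19 di-tert-butyl (2E,4E,7R,12S,13S)-13-{[(tert-butyldimethylsilyl)oxy]methyl}-12-hydroxy-3,5,7-trimethyltetradeca-2,4-dienedioate
Conditions: Pd2(dba)3 (5 mol %), AsPh3 (20 mol %), CuI (10 mol %), NMP, 40 °C
Reagents that add atoms: none
Why: Stille–Migita cross-coupling (zerovalent palladium, copper co-catalysis for the electron-poor stannane) of two alkenyl partners with retention of both geometries builds the (2E,4E)-dienoate; the free hydroxyl and the tert-butyl ester are inert.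

Step 12
Reactants: 19 di-tert-butyl (2E,4E,7R,12S,13S)-13-{[(tert-butyldimethylsilyl)oxy]methyl}-12-hydroxy-3,5,7-trimethyltetradeca-2,4-dienedioate; 13 (E)-3-(tributylstannyl)but-2-enoic acid
Product: 20 di-tert-butyl (2E,4E,7R,12S,13S)-13-{[(tert-butyldimethylsilyl)oxy]methyl}-3,5,7-trimethyl-12-{[(2E)-3-(tributylstannyl)but-2-enoyl]oxy}tetradeca-2,4-dienedioate
Conditions: 13 (3 equiv), N,N'-dicyclohexylcarbodiimide, DMAP, CH2Cl2, 0 °C → rt
Reagents that add atoms: none
Why: Steglich esterification of the secondary alcohol with an excess of the small acid; the carbinol C–O bond is not broken, so C12 keeps its S configuration, and the near-neutral conditions spare the C–Sn bond, the silyl ether and the β-acyloxy ester (no strong base, so no E1cB elimination).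

Step 13
Reactants: 10 (6R,8E)-9-iodo-6,8-dimethylnon-8-enal; 15 tert-butyl acrylate
Product: 22 tert-butyl (2R,3R,8R,10E)-3-hydroxy-2-(hydroxymethyl)-11-iodo-8,10-dimethylundec-10-enoate, via bis(boryl) aldol adduct 21 (not isolated)
Conditions: 15 (1.5 equiv), B2pin2 (1.2 equiv), Rh[iPr-Phebox](OAc)2(H2O) (2 mol %, antipode chosen for the (2R,3R) diad), toluene, 40 °C; then NaBO3·4H2O, THF/H2O, rt
Reagents that add atoms: bis(pinacolato)diboron, CC1(C)OB(OC1(C)C)B1OC(C)(C)C(C)(C)O1 (boron stays only in 21); sodium perborate, [Na+].[O-]OB=O (hydroxyl oxygen of the CH2OH group)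
Why: Proposed new method: the same rhodium-catalysed anti-selective borylative aldol three-component coupling as in step 9, run with the antipodal catalyst so that the chair addition of the (E)-rhodium enolate (from 1,4-borylrhodation of the acrylate) occurs on the opposite aldehyde face and gives the (2R,3R) anti diad; the closest known reactions are again the Rh(Phebox)-catalysed anti-selective reductive aldol coupling and the conjugate borylation of acrylates.

Step 14
Reactants: 22 tert-butyl (2R,3R,8R,10E)-3-hydroxy-2-(hydroxymethyl)-11-iodo-8,10-dimethylundec-10-enoate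
Product: 23 tert-butyl (2R,3R,8R,10E)-2-{[(tert-butyldimethylsilyl)oxy]methyl}-3-hydroxy-11-iodo-8,10-dimethylundec-10-enoate
Conditions: TBSCl (1.05 equiv), imidazole, CH2Cl2, −10 °C
Reagents that add atoms: tert-butyldimethylsilyl chloride, CC(C)(C)[Si](C)(C)Cl
Why: selective silylation of the primary hydroxyl under steric control, so that only the secondary β-hydroxyl can later lactonise.

Step 15
Reactants: 23 tert-butyl (2R,3R,8R,10E)-2-{[(tert-butyldimethylsilyl)oxy]methyl}-3-hydroxy-11-iodo-8,10-dimethylundec-10-enoate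
Product: 25 (2R,3R,8R,10E)-2-{[(tert-butyldimethylsilyl)oxy]methyl}-3-hydroxy-11-iodo-8,10-dimethylundec-10-enoic acid, via bis(trimethylsilyl) derivative 24 (not isolated)
Conditions: TMSOTf (3 equiv), 2,6-lutidine (4 equiv), CH2Cl2, 0 °C; then MeOH, citric acid (cat.), 0 °C
Reagents that add atoms: trimethylsilyl triflate, C[Si](C)(C)OS(=O)(=O)C(F)(F)F (silicon stays only in 24)
Why: silyl-triflate-mediated tert-butyl ester cleavage (O-silylation of the ester, loss of isobutene) gives the trimethylsilyl ester while the primary TBS ether survives; mild methanolysis then frees the acid and the transiently silylated secondary hydroxyl without touching the stereocentres.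

Step 16
Reactants: 25 (2R,3R,8R,10E)-2-{[(tert-butyldimethylsilyl)oxy]methyl}-3-hydroxy-11-iodo-8,10-dimethylundec-10-enoic acid
Product: 26 (3R,4R)-3-{[(tert-butyldimethylsilyl)oxy]methyl}-4-[(5R,7E)-8-iodo-5,7-dimethyloct-7-en-1-yl]oxetan-2-one
Conditions: PhSO2Cl (2 equiv), pyridine, 0 → 4 °C
Reagents that add atoms: none
Why: Adam β-lactonisation by carboxyl activation (mixed carboxylic–sulfonic anhydride) and attack of the β-hydroxyl on the acyl carbon, so both stereocentres are retained and the anti acid gives the trans-(3R,4R)-β-lactone, the only ring of the target.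

Step 17
Reactants: 20 di-tert-butyl (2E,4E,7R,12S,13S)-13-{[(tert-butyldimethylsilyl)oxy]methyl}-3,5,7-trimethyl-12-{[(2E)-3-(tributylstannyl)but-2-enoyl]oxy}tetradeca-2,4-dienedioate; 26 (3R,4R)-3-{[(tert-butyldimethylsilyl)oxy]methyl}-4-[(5R,7E)-8-iodo-5,7-dimethyloct-7-en-1-yl]oxetan-2-one
Product: 27 di-tert-butyl (2E,4E,7R,12S,13S)-13-{[(tert-butyldimethylsilyl)oxy]methyl}-12-{[(2E,4E,7R)-11-[(2R,3R)-3-{[(tert-butyldimethylsilyl)oxy]methyl}-4-oxooxetan-2-yl]-3,5,7-trimethylundeca-2,4-dienoyl]oxy}-3,5,7-trimethyltetradeca-2,4-dienedioate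
Conditions: Pd(PPh3)4 (10 mol %), Cu(O2CC4H3S) (copper thiophene-2-carboxylate, 1.5 equiv), [NBu4][Ph2PO2] (1.6 equiv), DMF, rt
Reagents that add atoms: none
Why: fragment-uniting Stille–Migita coupling that forms the C3–C4 diene bond of the acyl half under fluoride-free copper-carboxylate/phosphinate promotion (tin is scavenged as the phosphinate); the conditions are neutral and at room temperature, so the β-lactone, the β-acyloxy ester and the silyl ethers survive, and both alkene geometries are retained to give the second (2E,4E)-dienoate.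

Step 18
Reactants: 27 di-tert-butyl (2E,4E,7R,12S,13S)-13-{[(tert-butyldimethylsilyl)oxy]methyl}-12-{[(2E,4E,7R)-11-[(2R,3R)-3-{[(tert-butyldimethylsilyl)oxy]methyl}-4-oxooxetan-2-yl]-3,5,7-trimethylundeca-2,4-dienoyl]oxy}-3,5,7-trimethyltetradeca-2,4-dienedioate
Product: 28 (2E,4E,7R,12S,13S)-13-(hydroxymethyl)-12-{[(2E,4E,7R)-11-[(2R,3R)-3-(hydroxymethyl)-4-oxooxetan-2-yl]-3,5,7-trimethylundeca-2,4-dienoyl]oxy}-3,5,7-trimethyltetradeca-2,4-dienedioic acid
Conditions: TFA/CH2Cl2/H2O (30:65:5), 0 °C → rt; toluene co-evaporation; THF/pH 7 buffer, rt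
Reagents that add atoms: none
Why: global acidolysis in which both tert-butyl esters (alkyl–oxygen cleavage) and both primary TBS ethers are removed by aqueous TFA, conditions that β-lactones, the dienoates and the secondary ester linkage tolerate (transient trifluoroacetates are hydrolysed in the buffer); no stereocentre is touched.

## Compound list

1 | (S)-3-bromo-2-methylpropan-1-ol | OC[C@H](C)CBr | starting material
2 | 5-bromopent-1-ene | C=CCCCBr | starting material
3 | pent-4-en-1-ylmagnesium bromide | C=CCCC[Mg]Br | intermediate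
4 | (R)-2-methyloct-7-en-1-ol | OC[C@H](C)CCCCC=C | intermediate
5 | (R)-8-iodo-7-methyloct-1-ene | IC[C@H](C)CCCCC=C | intermediate
6 | lithium acetylide–ethane-1,2-diamine complex | [Li]C#C.NCCN | starting material
7 | (R)-4-methyldec-9-en-1-yne | C#CC[C@H](C)CCCCC=C | intermediate
8 | [(1E,4R)-2,4-dimethyldeca-1,9-dien-1-yl]dimethylalane | C[Al](C)/C=C(\C)C[C@H](C)CCCCC=C | intermediate
9 | (1E,4R)-1-iodo-2,4-dimethyldeca-1,9-diene | I/C=C(\C)C[C@H](C)CCCCC=C | intermediate
10 | (6R,8E)-9-iodo-6,8-dimethylnon-8-enal | I/C=C(\C)C[C@H](C)CCCCC=O | intermediate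
11 | ethyl but-2-ynoate | CC#CC(=O)OCC | starting material
12 | ethyl (E)-3-(tributylstannyl)but-2-enoate | CCOC(=O)/C=C(\C)[Sn](CCCC)(CCCC)CCCC | intermediate
13 | (E)-3-(tributylstannyl)but-2-enoic acid | OC(=O)/C=C(\C)[Sn](CCCC)(CCCC)CCCC | intermediate
14 | tert-butyl (E)-3-(tributylstannyl)but-2-enoate | CC(C)(C)OC(=O)/C=C(\C)[Sn](CCCC)(CCCC)CCCC | intermediate
15 | tert-butyl acrylate | C=CC(=O)OC(C)(C)C | starting material
16 | tert-butyl (2S,3S,8R,10E)-11-iodo-8,10-dimethyl-3-[(pinacolatoboryl)oxy]-2-[(pinacolatoboryl)methyl]undec-10-enoate | I/C=C(\C)C[C@H](C)CCCC[C@H](OB1OC(C)(C)C(C)(C)O1)[C@H](CB2OC(C)(C)C(C)(C)O2)C(=O)OC(C)(C)C | intermediate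
17 | tert-butyl (2S,3S,8R,10E)-3-hydroxy-2-(hydroxymethyl)-11-iodo-8,10-dimethylundec-10-enoate | I/C=C(\C)C[C@H](C)CCCC[C@H](O)[C@H](CO)C(=O)OC(C)(C)C | intermediate
18 | tert-butyl (2S,3S,8R,10E)-2-{[(tert-butyldimethylsilyl)oxy]methyl}-3-hydroxy-11-iodo-8,10-dimethylundec-10-enoate | I/C=C(\C)C[C@H](C)CCCC[C@H](O)[C@H](CO[Si](C)(C)C(C)(C)C)C(=O)OC(C)(C)C | intermediate
19 | di-tert-butyl (2E,4E,7R,12S,13S)-13-{[(tert-butyldimethylsilyl)oxy]methyl}-12-hydroxy-3,5,7-trimethyltetradeca-2,4-dienedioate | CC(=C\C(=O)OC(C)(C)C)/C=C(\C)C[C@H](C)CCCC[C@H](O)[C@H](CO[Si](C)(C)C(C)(C)C)C(=O)OC(C)(C)C | intermediate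
20 | di-tert-butyl (2E,4E,7R,12S,13S)-13-{[(tert-butyldimethylsilyl)oxy]methyl}-3,5,7-trimethyl-12-{[(2E)-3-(tributylstannyl)but-2-enoyl]oxy}tetradeca-2,4-dienedioate | CC(=C\C(=O)OC(C)(C)C)/C=C(\C)C[C@H](C)CCCC[C@H](OC(=O)/C=C(\C)[Sn](CCCC)(CCCC)CCCC)[C@H](CO[Si](C)(C)C(C)(C)C)C(=O)OC(C)(C)C | intermediate
21 | tert-butyl (2R,3R,8R,10E)-11-iodo-8,10-dimethyl-3-[(pinacolatoboryl)oxy]-2-[(pinacolatoboryl)methyl]undec-10-enoate | I/C=C(\C)C[C@H](C)CCCC[C@@H](OB1OC(C)(C)C(C)(C)O1)[C@@H](CB2OC(C)(C)C(C)(C)O2)C(=O)OC(C)(C)C | intermediate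
22 | tert-butyl (2R,3R,8R,10E)-3-hydroxy-2-(hydroxymethyl)-11-iodo-8,10-dimethylundec-10-enoate | I/C=C(\C)C[C@H](C)CCCC[C@@H](O)[C@@H](CO)C(=O)OC(C)(C)C | intermediate
23 | tert-butyl (2R,3R,8R,10E)-2-{[(tert-butyldimethylsilyl)oxy]methyl}-3-hydroxy-11-iodo-8,10-dimethylundec-10-enoate | I/C=C(\C)C[C@H](C)CCCC[C@@H](O)[C@@H](CO[Si](C)(C)C(C)(C)C)C(=O)OC(C)(C)C | intermediate
24 | trimethylsilyl (2R,3R,8R,10E)-2-{[(tert-butyldimethylsilyl)oxy]methyl}-11-iodo-8,10-dimethyl-3-[(trimethylsilyl)oxy]undec-10-enoate | I/C=C(\C)C[C@H](C)CCCC[C@@H](O[Si](C)(C)C)[C@@H](CO[Si](C)(C)C(C)(C)C)C(=O)O[Si](C)(C)C | intermediate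
25 | (2R,3R,8R,10E)-2-{[(tert-butyldimethylsilyl)oxy]methyl}-3-hydroxy-11-iodo-8,10-dimethylundec-10-enoic acid | I/C=C(\C)C[C@H](C)CCCC[C@@H](O)[C@@H](CO[Si](C)(C)C(C)(C)C)C(=O)O | intermediate
26 | (3R,4R)-3-{[(tert-butyldimethylsilyl)oxy]methyl}-4-[(5R,7E)-8-iodo-5,7-dimethyloct-7-en-1-yl]oxetan-2-one | I/C=C(\C)C[C@H](C)CCCC[C@H]1OC(=O)[C@@H]1CO[Si](C)(C)C(C)(C)C | intermediate
27 | di-tert-butyl (2E,4E,7R,12S,13S)-13-{[(tert-butyldimethylsilyl)oxy]methyl}-12-{[(2E,4E,7R)-11-[(2R,3R)-3-{[(tert-butyldimethylsilyl)oxy]methyl}-4-oxooxetan-2-yl]-3,5,7-trimethylundeca-2,4-dienoyl]oxy}-3,5,7-trimethyltetradeca-2,4-dienedioate | CC(=C\C(=O)OC(C)(C)C)/C=C(\C)C[C@H](C)CCCC[C@H](OC(=O)/C=C(C)/C=C(\C)C[C@H](C)CCCC[C@H]1OC(=O)[C@@H]1CO[Si](C)(C)C(C)(C)C)[C@H](CO[Si](C)(C)C(C)(C)C)C(=O)OC(C)(C)C | intermediate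
28 | (2E,4E,7R,12S,13S)-13-(hydroxymethyl)-12-{[(2E,4E,7R)-11-[(2R,3R)-3-(hydroxymethyl)-4-oxooxetan-2-yl]-3,5,7-trimethylundeca-2,4-dienoyl]oxy}-3,5,7-trimethyltetradeca-2,4-dienedioic acid | CC(=C\C(=O)O)/C=C(\C)C[C@H](C)CCCC[C@H](OC(=O)/C=C(C)/C=C(\C)C[C@H](C)CCCC[C@H]1OC(=O)[C@@H]1CO)[C@H](CO)C(=O)O | target

## Step count and risk

Total step count: 18 (steps 1–5 to the common aldehyde 10; steps 6–8 to the stannanes 13 and 14; steps 9–12 to 20; steps 13–16 to 26; steps 17 and 18).
Longest linear sequence: 11 steps (1, 2, 3, 4, 5, 9, 10, 11, 12, 17, 18; the branch through steps 13–16 is equally long), which is 61 % of the total.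

The three steps most likely to fail:

**Step 9 (the proposed new borylative aldol coupling, (2S,3S) series).** The reaction is unproven; direct borylation of the aldehyde or a poor anti/syn ratio could defeat it. The fallback sets out from aldehyde 10 and comes back to the route at diol 17, using only known chemistry. Roskamp homologation of 10 with tert-butyl diazoacetate and SnCl2 (CH2Cl2, rt) gives the β-keto ester tert-butyl (8R,10E)-11-iodo-8,10-dimethyl-3-oxoundec-10-enoate F1. Noyori hydrogenation of F1 with RuCl2[(S)-BINAP] (H2, 4 atm, MeOH, 40 °C) sets C3 and gives tert-butyl (3S,8R,10E)-3-hydroxy-11-iodo-8,10-dimethylundec-10-enoate F2. Fráter–Seebach alkylation of the dianion of F2 (LiN(iPr)2, 2.2 equiv, THF/DMPU, −78 → −30 °C) with 4-methoxybenzyl chloromethyl ether occurs anti to the alkoxide and gives tert-butyl (2S,3S,8R,10E)-3-hydroxy-11-iodo-2-{[(4-methoxybenzyl)oxy]methyl}-8,10-dimethylundec-10-enoate F3. DDQ in CH2Cl2/pH 7 buffer removes the 4-methoxybenzyl group and delivers 17.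

**Step 13 (the same new reaction with the antipodal catalyst, (2R,3R) series).** It stands or falls with step 9. The fallback sets out from aldehyde 10 and comes back at diol 22. The β-keto ester tert-butyl (8R,10E)-11-iodo-8,10-dimethyl-3-oxoundec-10-enoate F1, made from 10 as above, is hydrogenated with RuCl2[(R)-BINAP] (H2, 4 atm, MeOH, 40 °C) to tert-butyl (3R,8R,10E)-3-hydroxy-11-iodo-8,10-dimethylundec-10-enoate F4. Fráter–Seebach alkylation of its dianion with 4-methoxybenzyl chloromethyl ether gives the anti product tert-butyl (2R,3R,8R,10E)-3-hydroxy-11-iodo-2-{[(4-methoxybenzyl)oxy]methyl}-8,10-dimethylundec-10-enoate F5, and DDQ in CH2Cl2/pH 7 buffer gives 22.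

**Step 17 (Stille union of two large, sensitive fragments with an electron-poor, hindered stannane).** Slow transmetalation could let protodestannylation or homocoupling win. The fallback moves the union from the C–C bond to the ester C–O bond; it sets out from lactone 26 (using 13 and 19, both already on the route) and comes back at 27. Stille coupling of 26 with the small free acid 13 (Pd2(dba)3, AsPh3, CuI, NMP, rt), a far less demanding coupling, gives (2E,4E,7R)-11-[(2R,3R)-3-{[(tert-butyldimethylsilyl)oxy]methyl}-4-oxooxetan-2-yl]-3,5,7-trimethylundeca-2,4-dienoic acid F6. Steglich esterification of F6 with alcohol 19 (N,N'-dicyclohexylcarbodiimide, DMAP, CH2Cl2, rt) then gives 27; steps 12 and 17 are bypassed.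

## Further compounds

F1 | step 9 | tert-butyl (8R,10E)-11-iodo-8,10-dimethyl-3-oxoundec-10-enoate | I/C=C(\C)C[C@H](C)CCCCC(=O)CC(=O)OC(C)(C)C
F2 | step 9 | tert-butyl (3S,8R,10E)-3-hydroxy-11-iodo-8,10-dimethylundec-10-enoate | I/C=C(\C)C[C@H](C)CCCC[C@H](O)CC(=O)OC(C)(C)C
F3 | step 9 | tert-butyl (2S,3S,8R,10E)-3-hydroxy-11-iodo-2-{[(4-methoxybenzyl)oxy]methyl}-8,10-dimethylundec-10-enoate | I/C=C(\C)C[C@H](C)CCCC[C@H](O)[C@H](COCc1ccc(OC)cc1)C(=O)OC(C)(C)C
F4 | step 13 | tert-butyl (3R,8R,10E)-3-hydroxy-11-iodo-8,10-dimethylundec-10-enoate | I/C=C(\C)C[C@H](C)CCCC[C@@H](O)CC(=O)OC(C)(C)C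
F5 | step 13 | tert-butyl (2R,3R,8R,10E)-3-hydroxy-11-iodo-2-{[(4-methoxybenzyl)oxy]methyl}-8,10-dimethylundec-10-enoate | I/C=C(\C)C[C@H](C)CCCC[C@@H](O)[C@@H](COCc1ccc(OC)cc1)C(=O)OC(C)(C)C
F6 | step 17 | (2E,4E,7R)-11-[(2R,3R)-3-{[(tert-butyldimethylsilyl)oxy]methyl}-4-oxooxetan-2-yl]-3,5,7-trimethylundeca-2,4-dienoic acid | OC(=O)/C=C(C)/C=C(\C)C[C@H](C)CCCC[C@H]1OC(=O)[C@@H]1CO[Si](C)(C)C(C)(C)C
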